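**Retrosynthetic overview**
- Endgame: the 2-substituted butadiene comes from a terminal alkyne and ethylene (enyne metathesis). The 8-OH comes from Markovnikov hydration of a C7=C8 olefin. H9 and the side chain come from 1,2-addition to a C9 enone followed by palladium/formate hydrogenolysis. The 6-oxygen comes from γ-oxygenation of the same enone.
- Key disconnection: C3–C4 of ring A, opened to an alkenyl iodide (C3) and an isopropenyl group (C4=C18, C19) on C5. A domino Heck cyclisation–borylation closes ring A, builds the quaternary C4 and places boron (later the 18-OH) on C18.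
- Enabling feature: ring B (C5–C10) with C17 on C8 and the C4/C18/C19 unit on C5 is a p-menthane, that is, carvone. C4 is fully substituted and carries one CH3 and one CH2O, so the alkylpalladium formed on C18 has no β-hydrogen and can be trapped.
- Ring order: ring B is bought with (S)-carvone (C5 stereocentre), C10 is made quaternary by two α'-alkylations, and ring A is closed last.

Key step: step 5

Remark: labdane numbering (ring A = C1–C5 and C10; ring B = C5–C10; C17 on C8, C18/C19 on C4, C20 on C10) is used for all compounds, and the three starting materials are taken to be catalogue chemicals.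

**Step 1**
Reactants: 1 ethyl (Z)-3-iodoprop-2-enoate
Product: 2 (Z)-3-iodoprop-2-en-1-ol
Conditions: i-Bu2AlH (2.2 equiv), CH2Cl2, −78 to 0 °C; aq. potassium sodium tartrate
Reagents that add atoms: none
Why: Ester-to-alcohol reduction with i-Bu2AlH at low temperature, a 1,2-reduction that leaves the alkenyl iodide and its Z geometry untouched, with no stereocentre formed.

**Step 2**
Reactants: 2 (Z)-3-iodoprop-2-en-1-ol
Product: 3 (Z)-3-bromo-1-iodoprop-1-ene
Conditions: CBr4, PPh3, CH2Cl2, 0 °C
Reagents that add atoms: carbon tetrabromide BrC(Br)(Br)Br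
Why: Appel bromination turns the primary allylic alcohol into the bromide under neutral conditions by SN2 displacement of the oxyphosphonium group, without loss of the Z geometry.

**Step 3**
Reactants: 4 (S)-(+)-carvone
Product: 5 (5S,6R)-2,6-dimethyl-5-(prop-1-en-2-yl)cyclohex-2-en-1-one (trans-6-methylcarvone; the minor cis epimer is carried along)
Conditions: LiN(i-Pr)2, THF, −78 °C; MeI, −78 to 0 °C
Reagents that add atoms: iodomethane CI
Why: Kinetic α'-deprotonation of the enone at C10 and SN2 methylation of the cross-conjugated lithium enolate, the methyl entering mainly anti to the isopropenyl group, a configuration that step 4 erases again.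

**Step 4**
Reactants: 5 trans-6-methylcarvone; 3 (Z)-3-bromo-1-iodoprop-1-ene
Product: 6 (5R,6R)-6-[(Z)-3-iodoprop-2-en-1-yl]-2,6-dimethyl-5-(prop-1-en-2-yl)cyclohex-2-en-1-one (iodoallyl arm trans to isopropenyl)
Conditions: LiN(i-Pr)2, THF–DMPU, −78 °C; 3, −78 °C to rt
Reagents that add atoms: none
Why: Second kinetic α'-enolate alkylation, in which the planar C10 enolate takes the allylic bromide on the face anti to the neighbouring C5 isopropenyl group, setting quaternary C10 with the C1 arm trans and the C20 methyl cis to that group, while the alkenyl iodide is inert to the enolate.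

**Step 5**
Reactants: 6 iodoallyl dimethylcarvone
Product: 8 18-hydroxy-11,12,13,14,15,16-hexanor-ent-labda-2,7-dien-9-one (trans-fused; C19 methyl axial and syn to C20; CH2OH equatorial), via pinacol boronate 7 (not isolated)
Conditions: Pd2(dba)3 (2.5 mol %), P(o-tol)3 (10 mol %), KOAc (3 equiv), B2pin2 (1.3 equiv, slow addition), 1,4-dioxane, 80 °C; then 30% H2O2, pH 7 phosphate buffer, THF, 0 °C to rt
Reagents that add atoms: bis(pinacolato)diboron CC1(C)OB(OC1(C)C)B1OC(C)(C)C(C)(C)O1; hydrogen peroxide OO
Why: Zerovalent palladium inserts into the C3–iodine bond with retention of the Z geometry, the alkenylpalladium adds syn across the isopropenyl C4=C18 bond (C3 to C4, palladium to C18), and the neopentyl-type alkylpalladium, which has no β-hydrogen because C4 is now quaternary, transmetallates with acetate-activated B2pin2 and reductively eliminates to boronate 7, whose C–B bond is then oxidised with retention. The closest known reaction type is the domino intramolecular Heck (carbopalladation)–Miyaura borylation of halides tethered to 1,1-disubstituted alkenes, a member of the Heck cyclisation–anion capture family. Ring A closes in the 6-exo-trig mode, the 7-endo alternative being disfavoured as in other Heck cyclisations of this tether length, and the fusion is trans because the C1 arm on C10 and the C4 arm on C5 are trans-diequatorial on ring B. The only new stereocentre, C4, is controlled by C5 and C10: in the four-centre insertion the ligated palladium must sit on the open equatorial rim next to C6, since the other isopropenyl rotamer would press it against the axial C20 methyl, so C18 ends equatorial and the C19 methyl axial, syn to C20. Insertion must outrun direct borylation of the alkenylpalladium, which the alkene held gauche to the iodoallyl arm and the slow addition of B2pin2 secure, and the alkylpalladium must be trapped before 3-exo attack on C2=C3, which is slowed because the equatorial C4–C18 bond lies near the nodal plane of that π bond. The C7=C8 enone is out of reach of both organopalladium species and inert to B2pin2 without copper, and the neutral peroxide work-up avoids its nucleophilic epoxidation.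

**Step 6**
Reactants: 8 dienone alcohol
Product: 9 18-hydroxy-11,12,13,14,15,16-hexanor-ent-labd-7-en-9-one
Conditions: H2 (1 atm), RhCl(PPh3)3 (5 mol %), benzene–EtOH, rt
Reagents that add atoms: none
Why: Homogeneous hydrogenation with RhCl(PPh3)3 reduces the cis-disubstituted C2=C3 bond and leaves the trisubstituted conjugated C7=C8 bond, the selectivity known from carvone itself, and no stereocentre is formed.

**Step 7**
Reactants: 9 enone alcohol
Product: 10 9,18-bis(tert-butyldimethylsilyloxy)-11,12,13,14,15,16-hexanor-ent-labda-6,8-diene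
Conditions: TBSOTf (2.5 equiv), Et3N (4 equiv), CH2Cl2, 0 °C to rt
Reagents that add atoms: tert-butyldimethylsilyl triflate CC(C)(C)[Si](C)(C)OS(=O)(=O)C(F)(F)F
Why: Soft enolisation, in which O-silylation of the enone and γ-deprotonation at C6 (C10 is quaternary, so no α'-hydrogen competes) give the linear silyl dienol ether while the primary 18-OH is silylated in the same operation, with no stereocentre formed.

**Step 8**
Reactants: 10 bis-silyl dienol ether
Product: 11 6-hydroxy-18-(tert-butyldimethylsilyloxy)-11,12,13,14,15,16-hexanor-ent-labd-7-en-9-one (6-OH equatorial, anti to C19 and C20)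
Conditions: mCPBA (1.1 equiv), NaHCO3, CH2Cl2, −20 °C; aq. citric acid, THF
Reagents that add atoms: 3-chloroperbenzoic acid OOC(=O)c1cccc(Cl)c1
Why: Vinylogous Rubottom oxidation, in which the peracid attacks the terminal C6=C7 bond of the dienol ether as in steroidal 3,5-dienol ethers and from the face opposite the syn-axial C19 and C20 methyls, so collapse gives the γ-hydroxy enone with equatorial 6-OH, also the thermodynamically preferred epimer of this epimerisable centre.

**Step 9**
Reactants: 11 γ-hydroxy enone
Product: 12 6-(triethylsilyloxy)-18-(tert-butyldimethylsilyloxy)-11,12,13,14,15,16-hexanor-ent-labd-7-en-9-one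
Conditions: TESCl, imidazole, DMF, 0 °C
Reagents that add atoms: chlorotriethylsilane CC[Si](Cl)(CC)CC
Why: Standard silylation gives a secondary TES ether that survives the organolithium and palladium steps and can later be removed in the presence of the primary TBS ether, without touching any stereocentre.

**Step 10**
Reactants: 12 bis-silylated enone; 13 (4-iodobut-1-yn-1-yl)trimethylsilane
Product: 15 methyl carbonate of 6-(triethylsilyloxy)-18-(tert-butyldimethylsilyloxy)-14-(trimethylsilyl)-15,16-dinor-ent-labd-7-en-13-yn-9-ol (carbonate on the C20 face; side chain on the opposite face), via lithium alkoxide 14 (not isolated)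
Conditions: 13 (1.5 equiv), t-BuLi (3.0 equiv), Et2O–pentane, −78 °C; 12, −78 to −20 °C; ClCO2Me, −78 °C to rt
Reagents that add atoms: methyl chloroformate COC(=O)Cl
Why: Iodine–lithium exchange and 1,2-addition of the primary alkyllithium to the enone carbonyl from the face anti to the axial C20 methyl (axial attack, as in 1-decalones with an angular methyl) set C9, and the hindered alkoxide is acylated in situ to the allylic carbonate.

**Step 11**
Reactants: 15 tertiary allylic carbonate
Product: 16 6-(triethylsilyloxy)-18-(tert-butyldimethylsilyloxy)-14-(trimethylsilyl)-15,16-dinor-ent-labd-7-en-13-yne (H9 anti to C20; side chain equatorial)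
Conditions: Pd(OAc)2 (5 mol %), n-Bu3P (20 mol %), HCO2H (3 equiv), Et3N (4 equiv), THF, 50 °C
Reagents that add atoms: none
Why: Palladium-catalysed formate hydrogenolysis of an allylic carbonate (Tsuji-type), in which ionisation anti to the carbonate places palladium on the face opposite C20 and hydride passes from the palladium formate to the more substituted allyl terminus C9 on that same face, giving H9 anti to C20, the equatorial side chain and the C7=C8 olefin.

**Step 12**
Reactants: 16 C7=C8 olefin
Product: 18 6-(triethylsilyloxy)-18-(tert-butyldimethylsilyloxy)-14-(trimethylsilyl)-15,16-dinor-ent-labd-13-yn-8-ol (8-OH equatorial; C17 axial), via tertiary hydroperoxide 17 (not isolated)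
Conditions: Mn(dpm)3 (10 mol %), PhSiH3 (2 equiv), O2 (1 atm), i-PrOH–CH2Cl2, 0 °C; then P(OEt)3
Reagents that add atoms: dioxygen O=O
Why: Mukaiyama hydration, in which hydrogen-atom transfer to C7 gives the tertiary C8 radical that O2 captures from the equatorial side because the axial approach is blocked by the syn-axial C20 methyl, while the silyl-capped alkyne reacts more slowly than the trisubstituted olefin.

**Step 13**
Reactants: 18 TES-protected 8-ol
Product: 19 18-(tert-butyldimethylsilyloxy)-14-(trimethylsilyl)-15,16-dinor-ent-labd-13-yne-6,8-diol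
Conditions: AcOH–THF–H2O, 0 °C to rt
Reagents that add atoms: none
Why: Mild acid hydrolysis cleaves the secondary TES ether much faster than the primary neopentyl TBS ether or the C-silyl group, and no stereocentre is touched.

**Step 14**
Reactants: 19 6,8-diol
Product: 20 6-acetoxy-18-(tert-butyldimethylsilyloxy)-14-(trimethylsilyl)-15,16-dinor-ent-labd-13-yn-8-ol
Conditions: Ac2O, pyridine, DMAP (cat.), CH2Cl2, 0 °C to rt
Reagents that add atoms: acetic anhydride CC(=O)OC(C)=O
Why: DMAP-catalysed acetylation takes the secondary equatorial 6-OH and leaves the tertiary 8-OH, while the 18-oxygen is still masked.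

**Step 15**
Reactants: 20 silylated acetate
Product: 21 6-acetoxy-15,16-dinor-ent-labd-13-yne-8,18-diol
Conditions: TBAF–AcOH (1:1, 3 equiv), THF, 0 °C to rt
Reagents that add atoms: none
Why: Fluoride desilylation removes the O-TBS and the alkynyl C-TMS groups in one operation, and the acetic acid buffer suppresses acetate cleavage and acyl migration from O6 to O18.

**Step 16**
Reactants: 21 terminal alkyne
Product: 22 (1R,3S,4S,4aR,8S,8aS)-3-hydroxy-8-(hydroxymethyl)-3,4a,8-trimethyl-4-(3-methylidenepent-4-en-1-yl)decahydronaphthalen-1-yl acetate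
Conditions: ethylene (1 atm), second-generation Grubbs catalyst (H2IMes)(PCy3)Cl2Ru=CHPh (5 mol %), CH2Cl2, rt to 40 °C
Reagents that add atoms: ethylene C=C
Why: Ethylene–alkyne cross enyne metathesis converts the terminal alkyne into the 2-substituted 1,3-butadiene with full atom economy, tolerates free hydroxyls and the acetate, and touches no stereocentre.

**Compound list**
1 | ethyl (Z)-3-iodoprop-2-enoate | CCOC(=O)/C=C\I | starting material
2 | (Z)-3-iodoprop-2-en-1-ol | OC/C=C\I | intermediate
3 | (Z)-3-bromo-1-iodoprop-1-ene | BrC/C=C\I | intermediate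
4 | (S)-(+)-carvone | O=C1C[C@@H](C(C)=C)CC=C1C | starting material
5 | (5S,6R)-2,6-dimethyl-5-(prop-1-en-2-yl)cyclohex-2-en-1-one | O=C1[C@H](C)[C@@H](C(C)=C)CC=C1C | intermediate
6 | (5R,6R)-6-[(Z)-3-iodoprop-2-en-1-yl]-2,6-dimethyl-5-(prop-1-en-2-yl)cyclohex-2-en-1-one | O=C1[C@](C)(C/C=C\I)[C@@H](C(C)=C)CC=C1C | intermediate
7 | C18 pinacol boronate of the trans-fused 2,7-dien-9-one | O=C1[C@]2(C)CC=C[C@](C)(CB3OC(C)(C)C(C)(C)O3)[C@H]2CC=C1C | intermediate
8 | 18-hydroxy-hexanor-ent-labda-2,7-dien-9-one | O=C1[C@]2(C)CC=C[C@](C)(CO)[C@H]2CC=C1C | intermediate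
9 | 18-hydroxy-hexanor-ent-labd-7-en-9-one | O=C1[C@]2(C)CCC[C@](C)(CO)[C@H]2CC=C1C | intermediate
10 | 9,18-bis(TBS-oxy)-hexanor-ent-labda-6,8-diene | CC1=C(O[Si](C)(C)C(C)(C)C)[C@]2(C)CCC[C@](C)(CO[Si](C)(C)C(C)(C)C)[C@H]2C=C1 | intermediate
11 | 6-hydroxy-18-(TBS-oxy)-hexanor-ent-labd-7-en-9-one | O=C1[C@]2(C)CCC[C@](C)(CO[Si](C)(C)C(C)(C)C)[C@H]2[C@H](O)C=C1C | intermediate
12 | 6-(TES-oxy)-18-(TBS-oxy)-hexanor-ent-labd-7-en-9-one | O=C1[C@]2(C)CCC[C@](C)(CO[Si](C)(C)C(C)(C)C)[C@H]2[C@H](O[Si](CC)(CC)CC)C=C1C | intermediate
13 | (4-iodobut-1-yn-1-yl)trimethylsilane | C[Si](C)(C)C#CCCI | starting material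
14 | lithium C9 alkoxide | C[Si](C)(C)C#CCC[C@]1(O[Li])[C@]2(C)CCC[C@](C)(CO[Si](C)(C)C(C)(C)C)[C@H]2[C@H](O[Si](CC)(CC)CC)C=C1C | intermediate
15 | C9 methyl carbonate | C[Si](C)(C)C#CCC[C@]1(OC(=O)OC)[C@]2(C)CCC[C@](C)(CO[Si](C)(C)C(C)(C)C)[C@H]2[C@H](O[Si](CC)(CC)CC)C=C1C | intermediate
16 | 6-(TES-oxy)-18-(TBS-oxy)-14-TMS-15,16-dinor-ent-labd-7-en-13-yne | C[Si](C)(C)C#CCC[C@H]1[C@]2(C)CCC[C@](C)(CO[Si](C)(C)C(C)(C)C)[C@H]2[C@H](O[Si](CC)(CC)CC)C=C1C | intermediate
17 | C8 hydroperoxide | C[Si](C)(C)C#CCC[C@H]1[C@]2(C)CCC[C@](C)(CO[Si](C)(C)C(C)(C)C)[C@H]2[C@H](O[Si](CC)(CC)CC)C[C@]1(C)OO | intermediate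
18 | 8-ol with 6-OTES and 18-OTBS | C[Si](C)(C)C#CCC[C@H]1[C@]2(C)CCC[C@](C)(CO[Si](C)(C)C(C)(C)C)[C@H]2[C@H](O[Si](CC)(CC)CC)C[C@]1(C)O | intermediate
19 | 6,8-diol with 18-OTBS | C[Si](C)(C)C#CCC[C@H]1[C@]2(C)CCC[C@](C)(CO[Si](C)(C)C(C)(C)C)[C@H]2[C@H](O)C[C@]1(C)O | intermediate
20 | 6-acetate with 18-OTBS | C[Si](C)(C)C#CCC[C@H]1[C@]2(C)CCC[C@](C)(CO[Si](C)(C)C(C)(C)C)[C@H]2[C@H](OC(C)=O)C[C@]1(C)O | intermediate
21 | 6-acetoxy-15,16-dinor-ent-labd-13-yne-8,18-diol | C#CCC[C@H]1[C@]2(C)CCC[C@](C)(CO)[C@H]2[C@H](OC(C)=O)C[C@]1(C)O | intermediate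
22 | CNP0312185.1 | C=CC(=C)CC[C@H]1[C@]2(C)CCC[C@](C)(CO)[C@H]2[C@H](OC(C)=O)C[C@]1(C)O | target

**Step count**
- Total step count: 16.
- Longest linear sequence: 15 (from 1 through steps 1, 2 and 4–16; 14 from carvone).

**Steps most likely to fail**

**Step 5.**
- *What may go wrong:* borylation of the alkenylpalladium before it inserts, or 3-exo closure and ring-enlarging rearrangement of the neopentyl palladium before boron capture.
- *Fallback, from 6 back to 8:* the same bond is made by enolate alkenylation instead of carbopalladation. The isopropenyl group of 6 is epoxidised chemoselectively (mCPBA, NaHCO3, CH2Cl2, 0 °C) to the epoxide F1 (both C4 epimers). A Meinwald rearrangement (ZnBr2, toluene) gives the α-branched aldehyde F2. Palladium-catalysed intramolecular α-alkenylation of the aldehyde enolate (Pd(OAc)2, rac-BINAP, Cs2CO3, toluene, 90 °C) joins C3 to C4 and gives the quaternary aldehyde F3, with the formyl group expected on the equatorial rim for the same steric reason. Chemoselective aldehyde reduction (NaBH(OAc)3, THF) then returns to 8.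

**Step 11.**
- *What may go wrong:* sluggish ionisation of the hindered carbonate, β-hydride elimination of the allylpalladium to dienes, hydride delivery to C7, or loss of the neighbouring silyloxy group.
- *Fallback, from 12 back to 16 (it also bypasses step 10):* H9 is set by hydroboration instead. Wittig methylenation (Ph3P=CH2, THF, reflux) gives the exocyclic diene F4. 9-BBN adds to the terminal C11 from the face anti to C20 to give the B-alkyl borane F5. NaOH/H2O2 oxidation gives the homoallylic alcohol F6, and I2/PPh3/imidazole gives the iodide F7. Alkylation with lithiated 1-(trimethylsilyl)propyne (n-BuLi, THF–DMPU) completes the butynyl chain of 16.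

**Step 8.**
- *What may go wrong:* attack of the peracid on the C8=C9 enol ether bond (α- instead of γ-oxygenation), or poor facial selectivity at C6.
- *Fallback, from 10 back to 11:* a cycloaddition fixes both questions. Sensitised photooxygenation (O2, tetraphenylporphyrin, hν, CH2Cl2, −78 °C) adds singlet oxygen [4+2] across C6 and C9 of the cisoid ring-B diene from the face opposite C19 and C20, giving the silyl peroxyketal endoperoxide F8. Thiourea in MeOH cleaves the O–O bond, and the C9 silyl hemiketal collapses to 11.

**Further compounds**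
F1 | step 5 | isopropenyl epoxide of 6 (C4 epimers) | O=C1[C@](C)(C/C=C\I)[C@@H](C2(C)CO2)CC=C1C
F2 | step 5 | 2-substituted propanal from F1 (C4 epimers) | O=C1[C@](C)(C/C=C\I)[C@@H](C(C)C=O)CC=C1C
F3 | step 5 | 9-oxo-hexanor-ent-labda-2,7-dien-18-al | O=C1[C@]2(C)CC=C[C@](C)(C=O)[C@H]2CC=C1C
F4 | step 11 | C9 exocyclic methylene diene | C=C1[C@]2(C)CCC[C@](C)(CO[Si](C)(C)C(C)(C)C)[C@H]2[C@H](O[Si](CC)(CC)CC)C=C1C
F5 | step 11 | C11 B-alkyl-9-borabicyclo[3.3.1]nonane | B1(C2CCCC1CCC2)C[C@H]3[C@]4(C)CCC[C@](C)(CO[Si](C)(C)C(C)(C)C)[C@H]4[C@H](O[Si](CC)(CC)CC)C=C3C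
F6 | step 11 | C11 primary alcohol | OC[C@H]1[C@]2(C)CCC[C@](C)(CO[Si](C)(C)C(C)(C)C)[C@H]2[C@H](O[Si](CC)(CC)CC)C=C1C
F7 | step 11 | C11 primary iodide | IC[C@H]1[C@]2(C)CCC[C@](C)(CO[Si](C)(C)C(C)(C)C)[C@H]2[C@H](O[Si](CC)(CC)CC)C=C1C
F8 | step 8 | 6,9-endoperoxide of 10 | CC1=C[C@H]2OO[C@]1(O[Si](C)(C)C(C)(C)C)[C@]3(C)CCC[C@](C)(CO[Si](C)(C)C(C)(C)C)[C@@H]23
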